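The fractions of the charged solid substrate held as solid, dissolved substrate, quenched substrate, target, isomer of the product and side product (one side product counting as two) add up to one at every moment, so whatever leaves the solid must appear in one of the others.

solid substrate 1.5 M; solid reagent 1.95 M; protic impurity 0.0750 M; time 4.0 min

1. amount of target at 4.0 min, in percent of the solid substrate charged
2. the change that raises the amount of target at 4.0 min, in percent of the solid substrate charged most ("none" if none brings more than 2 percentage points) (noon / dusk / midnight / winter / none)
3. amount of target at 4.0 min, in percent of the solid substrate charged, after noon

- percentages count the solid substrate that a species holds: one side product counts as two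
- solid, in amounts per volume of the solution: solid substrate, solid reagent
- at the start none of the solid reagent is in solution
- at the start none of the solid substrate is in solution
- run time (flask): 4.0 min

- noon: doubling the solubility in step 1, all else as stated
- dusk: doubling the dissolution coefficient of step 4, all else as stated
- midnight: doubling the dissolution coefficient of step 1, all else as stated
- winter: doubling the solubility in step 4, all else as stated

    solid reagent ⇌ coupling partner, rate k1*(cs1 - [coupling partner]) while solid is left; crystals form when [coupling partner] > cs1 (cs1 = 0.35 M, k1 = 0.00695 s⁻¹)
    solid substrate + protic impurity → quenched substrate (k2 = 0.681 M⁻¹ s⁻¹)
    dissolved substrate + target → side product (k3 = 1.54 M⁻¹ s⁻¹)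
    solid substrate ⇌ dissolved substrate, rate k4*(cs4 - [dissolved substrate]) while solid is left; crystals form when [dissolved substrate] > cs4 (cs4 = 37 mM, k4 = 0.0300 s⁻¹)
    target ⇌ isomer of the product (K5 = 2.5, k5 = 0.0408 s⁻¹)
    dissolved substrate + coupling partner → target (k6 = 1.52 M⁻¹ s⁻¹)

*What comes first in this flask?* The protic impurity attacks the solid substrate with a half-life of 0.679 s, and its charge can take 5.00% of the solid substrate, which I write off at once.

*How much of the charge can reach the solution?* Solid substrate dissolves fastest into an empty solution, at its coefficient times its solubility, so I carry the dissolving ceiling, the fraction of the charge that this fastest rate delivers over the run, 17.8%. The solid reagent, reckoned the same way against the same charge, could deliver 38.9%, which is more.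

*But what keeps the solution empty?* The coupling's first-order constant for dissolved substrate, its rate constant times the coupling partner, passes the dissolving coefficient of solid substrate once the coupling partner stands above 1.32% of the charge, a level that the reagent's fastest rate reaches after 8.11 s, hardly any of the run. For the rest of the run, then, I take dissolving as the rate-limiting step, and the ceiling as the measure of what enters.

*Yet the ceiling isn't target.* No: target and isomer of the product relax towards each other in 17.5 s, far shorter than the run, so I estimate target at 28.6% of the pair, about 5.07% of the charge. My reckoning stops there, before the side product takes its share, so I name no best change.

The forecast goes further than I do and stands lower than my estimate: 3.4%, 4.3% after noon, and winter as the best change, on the ground that “Winter nearly doubles the supply”.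

The simulation gives 3.31%, and 4.35% after noon. The best change is none: noon adds 1 percentage point and winter 0.82 points, both under the margin of 2 points, and there the forecast and the flask part.

By 4.00 min this flask's solid has given up 15.4% of the charge to solution, less than the dissolving ceiling of 17.8% and 86.5% of it, with 3.31% standing as target, 6.51% as isomer of the product and 5.37% as side product. The neighbour charged with 0.38 M of solid substrate has a ceiling of 70.1% of its smaller charge, has given up 60.7% by 4.00 min, which is 86.6% of that ceiling, and holds 13.1% as target.

(The constants used here were set for the occasion; what happens was integrated by code.)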